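**Remark on the chemistry (assumptions).** Locants follow the eudesmanolide skeleton: C5–C10 carbocycle; C11, C12, C13 = α‑carbon, carbonyl and methylene of the lactone; C14 = hydroxymethyl carbon; C4(–C15)–C3–C2–C1 = side chain. TBDPS = tert‑butyldiphenylsilyl, TES = triethylsilyl, Tf = trifluoromethanesulfonyl. The facial sense of the auxiliary in step 7 is taken from the usual s‑trans enol ether model (aryl group shields one face); the enantiomeric auxiliary would give the mirror‑image ring.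

## Retrosynthetic overview

1. Eriolangin ⇐ bis‑silyl ether 26 ⇐ hydroxy acid 25 by Mitsunobu lactonisation (lactone ring closed last, with inversion at C8); C12 comes from CO on a C11 enol triflate, and the angelate is placed on O6 before that.
2. The C6–OH and the C5=C10 double bond ⇐ β,γ‑unsaturated ester 16 by epoxidation of C5=C6 and E1cB opening through C10–H.
3. Keto ester 14 ⇐ bicyclo[2.2.2]octenone 11: MeMgBr brings C13 to C11, then Pb(OAc)4 cuts the temporary C11–C14 bond.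
4. 11 ⇐ phenol 7 + methanol + enol ether 9 (oxidative dearomatisation, then [4+2]); this forms C9–C10 and C7–C8 and closes the carbocycle first. Enabling feature: C11 and C14 sit on C7 and C10, 1,4 across the carbocycle, so C7–C6–C5–C10–C14–C11 can be the ring of a 4‑alkyl‑2‑methoxyphenol (C11 = C–OH, C14 = C–OMe) and C8–C9 a vinyl ether.
5. 7 ⇐ O‑benzylvanillin by alkyne formation, carboalumination/oxirane opening and asymmetric hydrogenation (sets C4).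

Key step: step 7

## Forward route

Step 1
Reactants: 1 4‑(benzyloxy)‑3‑methoxybenzaldehyde
Product: 2 1‑(benzyloxy)‑4‑ethynyl‑2‑methoxybenzene
Conditions: dimethyl (1‑diazo‑2‑oxopropyl)phosphonate, K2CO3, MeOH, rt
Reagents that add atoms: dimethyl (1‑diazo‑2‑oxopropyl)phosphonate, CC(=O)C(=[N+]=[N-])P(=O)(OC)OC
Why: Ohira–Bestmann (Seyferth–Gilbert) homologation turns the aryl aldehyde into the terminal alkyne under mild base, and no stereocentre is involved.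

Step 2
Reactants: 2 1‑(benzyloxy)‑4‑ethynyl‑2‑methoxybenzene
Product: 4 (E)‑4‑[4‑(benzyloxy)‑3‑methoxyphenyl]pent‑3‑en‑1‑ol, via alkenylalane 3 (not isolated)
Conditions: AlMe3 (2.5 equiv), Cp2ZrCl2 (0.2 equiv), CH2Cl2, 0 °C to rt; then n‑BuLi, THF, −78 °C; oxirane, −78 to 0 °C; aq. HCl
Reagents that add atoms: trimethylaluminium, C[Al](C)C; oxirane, C1CO1
Why: Zirconium‑catalysed Negishi carboalumination adds methyl and aluminium syn (methyl to the aryl‑bearing carbon), and the derived alkenylalanate opens oxirane with retention, which fixes the (E)‑trisubstituted alkene.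

Step 3
Reactants: 4 (E)‑4‑[4‑(benzyloxy)‑3‑methoxyphenyl]pent‑3‑en‑1‑ol
Product: 5 (E)‑tert‑butyl{[4‑(4‑(benzyloxy)‑3‑methoxyphenyl)pent‑3‑en‑1‑yl]oxy}diphenylsilane
Conditions: TBDPSCl, imidazole, CH2Cl2, rt
Reagents that add atoms: tert‑butyl(chloro)diphenylsilane, CC(C)(C)[Si](Cl)(c1ccccc1)c1ccccc1
Why: Standard silylation of the primary alcohol gives a robust ether that survives every step up to the last one.

Step 4
Reactants: 5 (E)‑tert‑butyl{[4‑(4‑(benzyloxy)‑3‑methoxyphenyl)pent‑3‑en‑1‑yl]oxy}diphenylsilane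
Product: 6 (S)‑tert‑butyl{[4‑(4‑(benzyloxy)‑3‑methoxyphenyl)pentyl]oxy}diphenylsilane
Conditions: H2 (50 bar), [Ir(cod)(L)][B(C6H3(CF3)2)4] (1 mol %), L = (R)‑2‑[2‑(diphenylphosphanyl)phenyl]‑4‑tert‑butyl‑4,5‑dihydrooxazole, CH2Cl2, rt
Reagents that add atoms: none
Why: Iridium‑catalysed asymmetric hydrogenation of an (E)‑trisubstituted aryl alkene with a P,N ligand should set C4 as S under catalyst control, the ligand enantiomer being chosen by analogy with (E)‑α‑methylstilbene‑type substrates.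

Step 5
Reactants: 6 (S)‑tert‑butyl{[4‑(4‑(benzyloxy)‑3‑methoxyphenyl)pentyl]oxy}diphenylsilane
Product: 7 4‑[(2S)‑5‑(TBDPSO)pentan‑2‑yl]‑2‑methoxyphenol
Conditions: H2 (1 atm), Pd/C (10 %), EtOAc, rt
Reagents that add atoms: none
Why: Hydrogenolysis of the benzyl ether frees the phenol while the silyl ether and the benzylic C4 centre are untouched.

Step 6
Reactants: 8 (S)‑1‑(2,4,6‑triisopropylphenyl)ethanol
Product: 9 (S)‑1‑(2,4,6‑triisopropylphenyl)ethyl vinyl ether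
Conditions: butyl vinyl ether (solvent), Pd(OCOCF3)2 (2 mol %), 4,7‑diphenyl‑1,10‑phenanthroline, Et3N, 75 °C
Reagents that add atoms: butyl vinyl ether, C=COCCCC
Why: Palladium‑catalysed transfer vinylation (transetherification) converts the secondary alcohol into its vinyl ether without touching the carbinol stereocentre.

Step 7
Reactants: 7 4‑[(2S)‑5‑(TBDPSO)pentan‑2‑yl]‑2‑methoxyphenol; 9 (S)‑1‑(2,4,6‑triisopropylphenyl)ethyl vinyl ether
Product: 11 (1S,4S,7S)‑3,3‑dimethoxy‑5‑[(2S)‑5‑(TBDPSO)pentan‑2‑yl]‑7‑[(1S)‑1‑(2,4,6‑triisopropylphenyl)ethoxy]bicyclo[2.2.2]oct‑5‑en‑2‑one, via masked o‑benzoquinone 10 (not isolated)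
Conditions: PhI(OAc)2 (1.1 equiv, slow addition), 9 (5 equiv, excess recovered), NaHCO3, MeOH/CH2Cl2, 0 °C to rt
Reagents that add atoms: methanol, CO
Why: PhI(OAc)2 oxidises phenol 7 and methanol is trapped at the methoxy‑bearing carbon to give the masked o‑benzoquinone 10, a 6,6‑dimethoxycyclohexa‑2,4‑dienone that reacts at once as an electron‑poor diene with the electron‑rich enol ether 9 in an inverse‑electron‑demand Diels–Alder reaction, forming C9–C10 and C7–C8 in one concerted, asynchronous step. The closest known reaction type is the in situ masked o‑benzoquinone/enol ether Diels–Alder route to bicyclo[2.2.2]octenones, here run with a chiral enol ether. Two rings close by intermolecular suprafacial [4+2] cycloaddition: the carbocycle C5–C10 of the target and, sharing C7 and C10 with it, the temporary ring through C11 and C14 whose C11–C14 bond is cut in step 10. C7 and C10 are set together by suprafacial addition across the diene termini, C8 by the endo transition state that places the alkoxy group under the diene (syn to the C5=C6 bridge), and the absolute sense by the auxiliary, whose aryl group shields one face of the s‑trans enol ether so that C8 becomes S whatever the remote C4 centre prefers. The step needs regioselectivity (the CH2 terminus of 9 to the δ‑carbon C10 of the dienone and the oxygenated carbon to C7 next to the carbonyl, secured by the polarisation of the dienone), endo and facial selectivity (transition‑state preference and auxiliary), and chemoselectivity over dimerisation of 10 (excess 9 and slow addition of the oxidant).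

Step 8
Reactants: 11 (1S,4S,7S)‑3,3‑dimethoxy‑5‑[(2S)‑5‑(TBDPSO)pentan‑2‑yl]‑7‑[(1S)‑1‑(2,4,6‑triisopropylphenyl)ethoxy]bicyclo[2.2.2]oct‑5‑en‑2‑one
Product: 12 (1S,2R,4S,7S)‑3,3‑dimethoxy‑2‑methyl‑5‑[(2S)‑5‑(TBDPSO)pentan‑2‑yl]‑7‑[(1S)‑1‑(2,4,6‑triisopropylphenyl)ethoxy]bicyclo[2.2.2]oct‑5‑en‑2‑ol
Conditions: MeMgBr, THF, −78 to 0 °C; aq. NH4Cl
Reagents that add atoms: methylmagnesium bromide, C[Mg]Br
Why: Grignard 1,2‑addition to the only carbonyl (non‑enolisable, bridgehead α‑carbon) brings in C13; the new carbinol centre (attack from the alkene side) is inconsequential because it is destroyed in step 10.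

Step 9
Reactants: 12 (1S,2R,4S,7S)‑3,3‑dimethoxy‑2‑methyl‑5‑[(2S)‑5‑(TBDPSO)pentan‑2‑yl]‑7‑[(1S)‑1‑(2,4,6‑triisopropylphenyl)ethoxy]bicyclo[2.2.2]oct‑5‑en‑2‑ol
Product: 13 (1S,3R,4S,8S)‑3,8‑dihydroxy‑3‑methyl‑6‑[(2S)‑5‑(TBDPSO)pentan‑2‑yl]bicyclo[2.2.2]oct‑5‑en‑2‑one
Conditions: CF3CO2H/H2O (9:1), CH2Cl2, 0 °C to rt
Reagents that add atoms: water, O
Why: Acid cleaves the benzylic auxiliary ether through its stabilised cation and hydrolyses the dimethyl ketal to the α‑ketol in one operation, with the auxiliary alcohol recovered and no stereocentre touched.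

Step 10
Reactants: 13 (1S,3R,4S,8S)‑3,8‑dihydroxy‑3‑methyl‑6‑[(2S)‑5‑(TBDPSO)pentan‑2‑yl]bicyclo[2.2.2]oct‑5‑en‑2‑one
Product: 14 methyl (1S,4S,5S)‑4‑acetyl‑5‑hydroxy‑2‑[(2S)‑5‑(TBDPSO)pentan‑2‑yl]cyclohex‑2‑ene‑1‑carboxylate
Conditions: Pb(OAc)4, MeOH/benzene (1:1), 0 °C
Reagents that add atoms: methanol, CO
Why: Oxidative α‑ketol cleavage (glycol‑cleavage type, via the methanol hemiketal) cuts the temporary C11–C14 bond to give the C11 methyl ketone and the C14 methyl ester, which stay cis on C7 and C10 as fixed by the bicycle.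

Step 11
Reactants: 14 methyl (1S,4S,5S)‑4‑acetyl‑5‑hydroxy‑2‑[(2S)‑5‑(TBDPSO)pentan‑2‑yl]cyclohex‑2‑ene‑1‑carboxylate
Product: 15 methyl (1S,4S,5S)‑4‑acetyl‑2‑[(2S)‑5‑(TBDPSO)pentan‑2‑yl]‑5‑(triethylsilyloxy)cyclohex‑2‑ene‑1‑carboxylate
Conditions: TESCl, imidazole, DMF, 0 °C
Reagents that add atoms: chlorotriethylsilane, CC[Si](Cl)(CC)CC
Why: Mild silylation protects the C8 hydroxyl as an ether that can later be removed in the presence of the TBDPS ethers.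

Step 12
Reactants: 15 methyl (1S,4S,5S)‑4‑acetyl‑2‑[(2S)‑5‑(TBDPSO)pentan‑2‑yl]‑5‑(triethylsilyloxy)cyclohex‑2‑ene‑1‑carboxylate
Product: 16 methyl (1S,4S,5S)‑2‑[(2S)‑5‑(TBDPSO)pentan‑2‑yl]‑5‑(triethylsilyloxy)‑4‑[1‑(trifluoromethanesulfonyloxy)ethenyl]cyclohex‑2‑ene‑1‑carboxylate
Conditions: KN(SiMe3)2 (1.05 equiv), THF, −78 °C; PhNTf2, −78 to −20 °C
Reagents that add atoms: N‑phenylbis(trifluoromethanesulfonimide), O=S(=O)(N(c1ccccc1)S(=O)(=O)C(F)(F)F)C(F)(F)F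
Why: Kinetic deprotonation of the methyl ketone at the unhindered CH3 and O‑triflation give the terminal enol triflate, the low temperature avoiding removal of C10–H and β‑elimination of the C8 silyloxy group.

Step 13
Reactants: 16 methyl (1S,4S,5S)‑2‑[(2S)‑5‑(TBDPSO)pentan‑2‑yl]‑5‑(triethylsilyloxy)‑4‑[1‑(trifluoromethanesulfonyloxy)ethenyl]cyclohex‑2‑ene‑1‑carboxylate
Product: 17 2,3‑epoxide of 16 (oxirane oxygen on the ring face opposite to the C1 ester and the C4 alkenyl group)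
Conditions: mCPBA, NaHCO3, CH2Cl2, 0 °C
Reagents that add atoms: 3‑chloroperoxybenzoic acid, OOC(=O)c1cccc(Cl)c1
Why: Prilezhaev epoxidation attacks the only electron‑rich alkene (C5=C6) from the face anti to the cis‑disposed C7 and C10 substituents, which sets the future C6–O configuration trans to the C7 substituent.

Step 14
Reactants: 17 2,3‑epoxide of 16
Product: 18 methyl (3S,4S,5S)‑3‑hydroxy‑2‑[(2S)‑5‑(TBDPSO)pentan‑2‑yl]‑5‑(triethylsilyloxy)‑4‑[1‑(trifluoromethanesulfonyloxy)ethenyl]cyclohex‑1‑ene‑1‑carboxylate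
Conditions: DBU, toluene, 40 °C
Reagents that add atoms: none
Why: E1cB opening of the β,γ‑epoxy ester (C10–H is now the only acidic proton) expels the epoxide oxygen from C5, giving the tetrasubstituted C5=C10 enoate and the C6 alcohol with the configuration fixed in step 13.

Step 15
Reactants: 18 methyl (3S,4S,5S)‑3‑hydroxy‑2‑[(2S)‑5‑(TBDPSO)pentan‑2‑yl]‑5‑(triethylsilyloxy)‑4‑[1‑(trifluoromethanesulfonyloxy)ethenyl]cyclohex‑1‑ene‑1‑carboxylate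
Product: 19 1‑{(1S,2S,6S)‑2‑hydroxy‑4‑(hydroxymethyl)‑3‑[(2S)‑5‑(TBDPSO)pentan‑2‑yl]‑6‑(triethylsilyloxy)cyclohex‑3‑en‑1‑yl}ethenyl trifluoromethanesulfonate
Conditions: i‑Bu2AlH (3 equiv), CH2Cl2, −78 °C; aq. potassium sodium tartrate
Reagents that add atoms: none
Why: 1,2‑Reduction of the conjugated ester with i‑Bu2AlH gives the C14 allylic alcohol at low temperature, where the enol triflate and silyl ethers are inert.

Step 16
Reactants: 19 1‑{(1S,2S,6S)‑2‑hydroxy‑4‑(hydroxymethyl)‑3‑[(2S)‑5‑(TBDPSO)pentan‑2‑yl]‑6‑(triethylsilyloxy)cyclohex‑3‑en‑1‑yl}ethenyl trifluoromethanesulfonate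
Product: 20 1‑{(1S,2S,6S)‑2‑hydroxy‑4‑[(TBDPSO)methyl]‑3‑[(2S)‑5‑(TBDPSO)pentan‑2‑yl]‑6‑(triethylsilyloxy)cyclohex‑3‑en‑1‑yl}ethenyl trifluoromethanesulfonate
Conditions: TBDPSCl (1.05 equiv), imidazole, CH2Cl2, −20 to 0 °C
Reagents that add atoms: tert‑butyl(chloro)diphenylsilane, CC(C)(C)[Si](Cl)(c1ccccc1)c1ccccc1
Why: The bulky silyl chloride reacts selectively with the primary allylic hydroxyl and leaves the hindered secondary C6 hydroxyl free for acylation.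

Step 17
Reactants: 20 1‑{(1S,2S,6S)‑2‑hydroxy‑4‑[(TBDPSO)methyl]‑3‑[(2S)‑5‑(TBDPSO)pentan‑2‑yl]‑6‑(triethylsilyloxy)cyclohex‑3‑en‑1‑yl}ethenyl trifluoromethanesulfonate; 21 angelic acid [(Z)‑2‑methylbut‑2‑enoic acid]
Product: 23 (1S,2S,6S)‑4‑[(TBDPSO)methyl]‑3‑[(2S)‑5‑(TBDPSO)pentan‑2‑yl]‑6‑(triethylsilyloxy)‑1‑[1‑(trifluoromethanesulfonyloxy)ethenyl]cyclohex‑3‑en‑2‑yl (2Z)‑2‑methylbut‑2‑enoate, via mixed anhydride 22 (not isolated)
Conditions: 21, 2,4,6‑trichlorobenzoyl chloride, Et3N, toluene, rt; then 20, 80 °C (no nucleophilic catalyst)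
Reagents that add atoms: none
Why: Yamaguchi‑type mixed‑anhydride esterification without a nucleophilic amine catalyst acylates the hindered C6 alcohol with retention and should avoid isomerisation of the angelate to the tiglate.

Step 18
Reactants: 23 (1S,2S,6S)‑4‑[(TBDPSO)methyl]‑3‑[(2S)‑5‑(TBDPSO)pentan‑2‑yl]‑6‑(triethylsilyloxy)‑1‑[1‑(trifluoromethanesulfonyloxy)ethenyl]cyclohex‑3‑en‑2‑yl (2Z)‑2‑methylbut‑2‑enoate
Product: 24 2‑{(1S,2S,6S)‑2‑[(2Z)‑2‑methylbut‑2‑enoyloxy]‑4‑[(TBDPSO)methyl]‑3‑[(2S)‑5‑(TBDPSO)pentan‑2‑yl]‑6‑(triethylsilyloxy)cyclohex‑3‑en‑1‑yl}prop‑2‑enoic acid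
Conditions: CO (1 atm), Pd(OAc)2 (5 mol %), Fe(C5H4PPh2)2 (dppf), Et3N, H2O, DMF, 50 °C
Reagents that add atoms: carbon monoxide, [C-]#[O+]; water, O
Why: Palladium‑catalysed hydroxycarbonylation of the alkenyl triflate (oxidative addition to zerovalent palladium, CO insertion, hydrolysis of the acyl complex) introduces C12 as the α‑substituted acrylic acid.

Step 19
Reactants: 24 2‑{(1S,2S,6S)‑2‑[(2Z)‑2‑methylbut‑2‑enoyloxy]‑4‑[(TBDPSO)methyl]‑3‑[(2S)‑5‑(TBDPSO)pentan‑2‑yl]‑6‑(triethylsilyloxy)cyclohex‑3‑en‑1‑yl}prop‑2‑enoic acid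
Product: 25 2‑{(1R,2S,6S)‑6‑hydroxy‑2‑[(2Z)‑2‑methylbut‑2‑enoyloxy]‑4‑[(TBDPSO)methyl]‑3‑[(2S)‑5‑(TBDPSO)pentan‑2‑yl]cyclohex‑3‑en‑1‑yl}prop‑2‑enoic acid
Conditions: pyridinium p‑toluenesulfonate, MeOH/CH2Cl2, 0 °C
Reagents that add atoms: none
Why: Mild acid methanolysis removes the secondary triethylsilyl ether much faster than the two primary TBDPS ethers (the descriptor at C7 changes only through priorities).

Step 20
Reactants: 25 2‑{(1R,2S,6S)‑6‑hydroxy‑2‑[(2Z)‑2‑methylbut‑2‑enoyloxy]‑4‑[(TBDPSO)methyl]‑3‑[(2S)‑5‑(TBDPSO)pentan‑2‑yl]cyclohex‑3‑en‑1‑yl}prop‑2‑enoic acid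
Product: 26 1,14‑bis‑O‑(tert‑butyldiphenylsilyl)eriolangin
Conditions: PPh3, diisopropyl azodicarboxylate, THF (0.01 M), 0 °C to rt
Reagents that add atoms: none
Why: Mitsunobu lactonisation lets the acrylate carboxylate displace the activated C8 oxygen intramolecularly (5‑exo‑tet SN2, nucleophile held on the face opposite to the leaving group), inverting C8 to R and giving the cis‑fused α‑methylene lactone.

Step 21
Reactants: 26 1,14‑bis‑O‑(tert‑butyldiphenylsilyl)eriolangin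
Product: 27 eriolangin
Conditions: HF·pyridine, pyridine/THF, 0 °C to rt
Reagents that add atoms: none
Why: Buffered fluoride cleaves both primary silyl ethers without base, so the angelate and the α‑methylene lactone should survive.

## Compound list

1 | 4‑(benzyloxy)‑3‑methoxybenzaldehyde | COc1cc(C=O)ccc1OCc1ccccc1 | starting material
2 | 1‑(benzyloxy)‑4‑ethynyl‑2‑methoxybenzene | COc1cc(C#C)ccc1OCc1ccccc1 | intermediate
3 | (E)‑[2‑(4‑(benzyloxy)‑3‑methoxyphenyl)prop‑1‑enyl]dimethylalane | COc1cc(/C(C)=C/[Al](C)C)ccc1OCc1ccccc1 | intermediate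
4 | (E)‑4‑[4‑(benzyloxy)‑3‑methoxyphenyl]pent‑3‑en‑1‑ol | COc1cc(/C(C)=C/CCO)ccc1OCc1ccccc1 | intermediate
5 | (E)‑tert‑butyl{[4‑(4‑(benzyloxy)‑3‑methoxyphenyl)pent‑3‑en‑1‑yl]oxy}diphenylsilane | COc1cc(/C(C)=C/CCO[Si](c2ccccc2)(c2ccccc2)C(C)(C)C)ccc1OCc1ccccc1 | intermediate
6 | (S)‑tert‑butyl{[4‑(4‑(benzyloxy)‑3‑methoxyphenyl)pentyl]oxy}diphenylsilane | COc1cc([C@@H](C)CCCO[Si](c2ccccc2)(c2ccccc2)C(C)(C)C)ccc1OCc1ccccc1 | intermediate
7 | 4‑[(2S)‑5‑(TBDPSO)pentan‑2‑yl]‑2‑methoxyphenol | COc1cc([C@@H](C)CCCO[Si](c2ccccc2)(c2ccccc2)C(C)(C)C)ccc1O | intermediate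
8 | (S)‑1‑(2,4,6‑triisopropylphenyl)ethanol | C[C@H](O)c1c(C(C)C)cc(C(C)C)cc1C(C)C | starting material
9 | (S)‑1‑(2,4,6‑triisopropylphenyl)ethyl vinyl ether | C=CO[C@@H](C)c1c(C(C)C)cc(C(C)C)cc1C(C)C | intermediate
10 | 6,6‑dimethoxy‑4‑[(2S)‑5‑(TBDPSO)pentan‑2‑yl]cyclohexa‑2,4‑dien‑1‑one (masked o‑benzoquinone) | COC1(OC)C=C([C@@H](C)CCCO[Si](c2ccccc2)(c2ccccc2)C(C)(C)C)C=CC1=O | intermediate
11 | (1S,4S,7S)‑3,3‑dimethoxy‑5‑[(2S)‑5‑(TBDPSO)pentan‑2‑yl]‑7‑[(1S)‑1‑(2,4,6‑triisopropylphenyl)ethoxy]bicyclo[2.2.2]oct‑5‑en‑2‑one (7‑alkoxy syn to the C5=C6 bridge) | O=C1[C@H]2C=C([C@@H](C)CCCO[Si](c3ccccc3)(c3ccccc3)C(C)(C)C)[C@H](C[C@@H]2O[C@@H](C)c4c(C(C)C)cc(C(C)C)cc4C(C)C)C1(OC)OC | intermediate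
12 | (1S,2R,4S,7S)‑3,3‑dimethoxy‑2‑methyl‑5‑[(2S)‑5‑(TBDPSO)pentan‑2‑yl]‑7‑[(1S)‑1‑(2,4,6‑triisopropylphenyl)ethoxy]bicyclo[2.2.2]oct‑5‑en‑2‑ol | C[C@@]1(O)[C@H]2C=C([C@@H](C)CCCO[Si](c3ccccc3)(c3ccccc3)C(C)(C)C)[C@H](C[C@@H]2O[C@@H](C)c4c(C(C)C)cc(C(C)C)cc4C(C)C)C1(OC)OC | intermediate
13 | (1S,3R,4S,8S)‑3,8‑dihydroxy‑3‑methyl‑6‑[(2S)‑5‑(TBDPSO)pentan‑2‑yl]bicyclo[2.2.2]oct‑5‑en‑2‑one | C[C@@]1(O)[C@H]2C=C([C@@H](C)CCCO[Si](c3ccccc3)(c3ccccc3)C(C)(C)C)[C@H](C[C@@H]2O)C1=O | intermediate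
14 | methyl (1S,4S,5S)‑4‑acetyl‑5‑hydroxy‑2‑[(2S)‑5‑(TBDPSO)pentan‑2‑yl]cyclohex‑2‑ene‑1‑carboxylate | CC(=O)[C@H]1C=C([C@@H](C)CCCO[Si](c2ccccc2)(c2ccccc2)C(C)(C)C)[C@@H](C(=O)OC)C[C@@H]1O | intermediate
15 | methyl (1S,4S,5S)‑4‑acetyl‑2‑[(2S)‑5‑(TBDPSO)pentan‑2‑yl]‑5‑(triethylsilyloxy)cyclohex‑2‑ene‑1‑carboxylate | CC(=O)[C@H]1C=C([C@@H](C)CCCO[Si](c2ccccc2)(c2ccccc2)C(C)(C)C)[C@@H](C(=O)OC)C[C@@H]1O[Si](CC)(CC)CC | intermediate
16 | methyl (1S,4S,5S)‑2‑[(2S)‑5‑(TBDPSO)pentan‑2‑yl]‑5‑(triethylsilyloxy)‑4‑[1‑(trifluoromethanesulfonyloxy)ethenyl]cyclohex‑2‑ene‑1‑carboxylate | C=C(OS(=O)(=O)C(F)(F)F)[C@H]1C=C([C@@H](C)CCCO[Si](c2ccccc2)(c2ccccc2)C(C)(C)C)[C@@H](C(=O)OC)C[C@@H]1O[Si](CC)(CC)CC | intermediate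
17 | 2,3‑epoxide of 16 (oxirane oxygen anti to the ester and the triflyloxyvinyl group) | C=C(OS(=O)(=O)C(F)(F)F)[C@H]1[C@@H]2O[C@]2([C@@H](C)CCCO[Si](c3ccccc3)(c3ccccc3)C(C)(C)C)[C@@H](C(=O)OC)C[C@@H]1O[Si](CC)(CC)CC | intermediate
18 | methyl (3S,4S,5S)‑3‑hydroxy‑2‑[(2S)‑5‑(TBDPSO)pentan‑2‑yl]‑5‑(triethylsilyloxy)‑4‑[1‑(trifluoromethanesulfonyloxy)ethenyl]cyclohex‑1‑ene‑1‑carboxylate | C=C(OS(=O)(=O)C(F)(F)F)[C@H]1[C@H](O)C([C@@H](C)CCCO[Si](c2ccccc2)(c2ccccc2)C(C)(C)C)=C(C(=O)OC)C[C@@H]1O[Si](CC)(CC)CC | intermediate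
19 | 1‑{(1S,2S,6S)‑2‑hydroxy‑4‑(hydroxymethyl)‑3‑[(2S)‑5‑(TBDPSO)pentan‑2‑yl]‑6‑(triethylsilyloxy)cyclohex‑3‑en‑1‑yl}ethenyl trifluoromethanesulfonate | C=C(OS(=O)(=O)C(F)(F)F)[C@H]1[C@H](O)C([C@@H](C)CCCO[Si](c2ccccc2)(c2ccccc2)C(C)(C)C)=C(CO)C[C@@H]1O[Si](CC)(CC)CC | intermediate
20 | 1‑{(1S,2S,6S)‑2‑hydroxy‑4‑[(TBDPSO)methyl]‑3‑[(2S)‑5‑(TBDPSO)pentan‑2‑yl]‑6‑(triethylsilyloxy)cyclohex‑3‑en‑1‑yl}ethenyl trifluoromethanesulfonate | C=C(OS(=O)(=O)C(F)(F)F)[C@H]1[C@H](O)C([C@@H](C)CCCO[Si](c2ccccc2)(c2ccccc2)C(C)(C)C)=C(CO[Si](c2ccccc2)(c2ccccc2)C(C)(C)C)C[C@@H]1O[Si](CC)(CC)CC | intermediate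
21 | angelic acid, (Z)‑2‑methylbut‑2‑enoic acid | C/C=C(/C)C(=O)O | starting material
22 | (Z)‑2‑methylbut‑2‑enoic 2,4,6‑trichlorobenzoic anhydride | C/C=C(/C)C(=O)OC(=O)c1c(Cl)cc(Cl)cc1Cl | intermediate
23 | (1S,2S,6S)‑4‑[(TBDPSO)methyl]‑3‑[(2S)‑5‑(TBDPSO)pentan‑2‑yl]‑6‑(triethylsilyloxy)‑1‑[1‑(trifluoromethanesulfonyloxy)ethenyl]cyclohex‑3‑en‑2‑yl (2Z)‑2‑methylbut‑2‑enoate | C=C(OS(=O)(=O)C(F)(F)F)[C@H]1[C@H](OC(=O)/C(C)=C\C)C([C@@H](C)CCCO[Si](c2ccccc2)(c2ccccc2)C(C)(C)C)=C(CO[Si](c2ccccc2)(c2ccccc2)C(C)(C)C)C[C@@H]1O[Si](CC)(CC)CC | intermediate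
24 | 2‑{(1S,2S,6S)‑2‑[(2Z)‑2‑methylbut‑2‑enoyloxy]‑4‑[(TBDPSO)methyl]‑3‑[(2S)‑5‑(TBDPSO)pentan‑2‑yl]‑6‑(triethylsilyloxy)cyclohex‑3‑en‑1‑yl}prop‑2‑enoic acid | C=C(C(=O)O)[C@H]1[C@H](OC(=O)/C(C)=C\C)C([C@@H](C)CCCO[Si](c2ccccc2)(c2ccccc2)C(C)(C)C)=C(CO[Si](c2ccccc2)(c2ccccc2)C(C)(C)C)C[C@@H]1O[Si](CC)(CC)CC | intermediate
25 | 2‑{(1R,2S,6S)‑6‑hydroxy‑2‑[(2Z)‑2‑methylbut‑2‑enoyloxy]‑4‑[(TBDPSO)methyl]‑3‑[(2S)‑5‑(TBDPSO)pentan‑2‑yl]cyclohex‑3‑en‑1‑yl}prop‑2‑enoic acid | C=C(C(=O)O)[C@H]1[C@H](OC(=O)/C(C)=C\C)C([C@@H](C)CCCO[Si](c2ccccc2)(c2ccccc2)C(C)(C)C)=C(CO[Si](c2ccccc2)(c2ccccc2)C(C)(C)C)C[C@@H]1O | intermediate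
26 | 1,14‑bis‑O‑(tert‑butyldiphenylsilyl)eriolangin | C=C1C(=O)O[C@@H]2CC(CO[Si](c3ccccc3)(c3ccccc3)C(C)(C)C)=C([C@@H](C)CCCO[Si](c3ccccc3)(c3ccccc3)C(C)(C)C)[C@@H](OC(=O)/C(C)=C\C)[C@H]12 | intermediate
27 | eriolangin | C=C1C(=O)O[C@@H]2CC(CO)=C([C@@H](C)CCCO)[C@@H](OC(=O)/C(C)=C\C)[C@H]12 | target

## Step count and risks

Total step count: 21. Longest linear sequence: 20 steps (steps 1–5, then 7–21; step 6 is a one‑step branch).

**Risk 1, step 7.** The auxiliary may discriminate the two faces poorly (the C4 centre gives no help), and the hindered enol ether may lose to dimerisation of the dienone. Fallback: set out from 7 and run the same oxidative dearomatisation/cycloaddition with tert‑butyl vinyl ether in large excess, a dienophile class with close precedent. This gives the tert‑butyl ether adduct F1 together with its ring‑diastereomer (about 1:1). MeMgBr converts the mixture into the tertiary alcohol F2, and CF3CO2H/H2O removes the tert‑butyl group and the ketal to give 13 plus its ring‑diastereomer. Burkholderia cepacia lipase with vinyl acetate then acetylates the unwanted (8R)‑configured diastereomer, following the usual empirical preference of lipases for secondary alcohols, to give the acetate F3, which is removed by chromatography. Unreacted 13 re‑enters the route at step 10; stereocontrol is thus replaced by enzymatic separation.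

**Risk 2, step 12.** Deprotonation at C10 (α to the ester and allylic) may compete with kinetic enolisation of the methyl ketone and move the ring double bond into conjugation; the C8 silyloxy group may also be eliminated. Fallback: set out from 13 and cleave the α‑ketol with NaIO4 in aqueous MeOH to the keto acid F4. Silylation (TESCl, imidazole; the silyl ester falls off on aqueous work‑up) gives the silyl ether acid F5. With KN(SiMe3)2 (2.1 equiv) the carboxylate forms first, and its α‑C–H is then no longer acidic enough to compete, so PhNTf2 gives the enol triflate acid F6 cleanly. Me3SiCHN2 in MeOH esterifies F6 to 16, where the route is rejoined.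

**Risk 3, step 20.** The activated C8 oxygen may be eliminated (to a C7=C8 or C8=C9 alkene) instead of being displaced by the carboxylate. Fallback: set out from 23 and remove the triethylsilyl group (pyridinium p‑toluenesulfonate, MeOH) to give the alcohol F7. Dess–Martin oxidation gives the ketone F8. LiBH(s‑Bu)3 at −78 °C attacks anti to the C7 substituent (equatorial attack) and gives the cis alcohol F9, so C8 is set by reduction rather than by substitution. Palladium‑catalysed carbonylative lactonisation of F9 (CO, Pd(OAc)2, dppf, Et3N) closes the lactone with retention and returns to the route at 26.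

Further compounds

F1 | step 7 | (1S,4S,7S)‑7‑tert‑butoxy‑3,3‑dimethoxy‑5‑[(2S)‑5‑(TBDPSO)pentan‑2‑yl]bicyclo[2.2.2]oct‑5‑en‑2‑one | O=C1[C@H]2C=C([C@@H](C)CCCO[Si](c3ccccc3)(c3ccccc3)C(C)(C)C)[C@H](C[C@@H]2OC(C)(C)C)C1(OC)OC
F2 | step 7 | (1S,2R,4S,7S)‑7‑tert‑butoxy‑3,3‑dimethoxy‑2‑methyl‑5‑[(2S)‑5‑(TBDPSO)pentan‑2‑yl]bicyclo[2.2.2]oct‑5‑en‑2‑ol | C[C@@]1(O)[C@H]2C=C([C@@H](C)CCCO[Si](c3ccccc3)(c3ccccc3)C(C)(C)C)[C@H](C[C@@H]2OC(C)(C)C)C1(OC)OC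
F3 | step 7 | (1R,3S,4R,8R)‑3‑hydroxy‑3‑methyl‑2‑oxo‑6‑[(2S)‑5‑(TBDPSO)pentan‑2‑yl]bicyclo[2.2.2]oct‑5‑en‑8‑yl acetate (unwanted ring‑diastereomer) | C[C@]1(O)[C@@H]2C=C([C@@H](C)CCCO[Si](c3ccccc3)(c3ccccc3)C(C)(C)C)[C@@H](C[C@H]2OC(C)=O)C1=O
F4 | step 12 | (1S,4S,5S)‑4‑acetyl‑5‑hydroxy‑2‑[(2S)‑5‑(TBDPSO)pentan‑2‑yl]cyclohex‑2‑ene‑1‑carboxylic acid | CC(=O)[C@H]1C=C([C@@H](C)CCCO[Si](c2ccccc2)(c2ccccc2)C(C)(C)C)[C@@H](C(=O)O)C[C@@H]1O
F5 | step 12 | (1S,4S,5S)‑4‑acetyl‑2‑[(2S)‑5‑(TBDPSO)pentan‑2‑yl]‑5‑(triethylsilyloxy)cyclohex‑2‑ene‑1‑carboxylic acid | CC(=O)[C@H]1C=C([C@@H](C)CCCO[Si](c2ccccc2)(c2ccccc2)C(C)(C)C)[C@@H](C(=O)O)C[C@@H]1O[Si](CC)(CC)CC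
F6 | step 12 | (1S,4S,5S)‑2‑[(2S)‑5‑(TBDPSO)pentan‑2‑yl]‑5‑(triethylsilyloxy)‑4‑[1‑(trifluoromethanesulfonyloxy)ethenyl]cyclohex‑2‑ene‑1‑carboxylic acid | C=C(OS(=O)(=O)C(F)(F)F)[C@H]1C=C([C@@H](C)CCCO[Si](c2ccccc2)(c2ccccc2)C(C)(C)C)[C@@H](C(=O)O)C[C@@H]1O[Si](CC)(CC)CC
F7 | step 20 | (1R,2S,6S)‑6‑hydroxy‑4‑[(TBDPSO)methyl]‑3‑[(2S)‑5‑(TBDPSO)pentan‑2‑yl]‑1‑[1‑(trifluoromethanesulfonyloxy)ethenyl]cyclohex‑3‑en‑2‑yl (2Z)‑2‑methylbut‑2‑enoate | C=C(OS(=O)(=O)C(F)(F)F)[C@H]1[C@H](OC(=O)/C(C)=C\C)C([C@@H](C)CCCO[Si](c2ccccc2)(c2ccccc2)C(C)(C)C)=C(CO[Si](c2ccccc2)(c2ccccc2)C(C)(C)C)C[C@@H]1O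
F8 | step 20 | C8 ketone of F7 (6‑oxo compound, C7 configuration unchanged) | C=C(OS(=O)(=O)C(F)(F)F)[C@H]1[C@H](OC(=O)/C(C)=C\C)C([C@@H](C)CCCO[Si](c2ccccc2)(c2ccccc2)C(C)(C)C)=C(CO[Si](c2ccccc2)(c2ccccc2)C(C)(C)C)CC1=O
F9 | step 20 | C8 epimer of F7 (hydroxyl cis to the triflyloxyvinyl group) | C=C(OS(=O)(=O)C(F)(F)F)[C@H]1[C@H](OC(=O)/C(C)=C\C)C([C@@H](C)CCCO[Si](c2ccccc2)(c2ccccc2)C(C)(C)C)=C(CO[Si](c2ccccc2)(c2ccccc2)C(C)(C)C)C[C@H]1O
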